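**Plan**

- Retrosynthesis: the aryl silyl ether is cleaved last; the C4 carbonyl goes back to the CH2 group of a 2-aryl-4H-chromene, and this to a 2-silyloxychromane by loss of silanol.
- Ring C is then cut at O1–C2 and C3–C4 (hetero-Diels–Alder) and ring A at C4a–C8a (6π electrocyclisation), giving a 4-allenylcyclobutenone and the silyl enol ether of the ring B ketone.
- Enabling feature: ring A carries four adjacent methoxy groups (C5 to C8) next to O1 on C8a and the C4 carbon on C4a. This fully substituted ring maps onto dimethyl squarate plus methoxyallene, which deliver it as an o-quinone methide whose O1–C8a–C4a–C4 oxadiene closes ring C.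
- Forward: squarate plus lithiated methoxyallene, O-methylation, then one thermal operation that builds ring A and then ring C; silanol loss, C4 oxidation and desilylation complete the flavone.
- Stereochemistry: the target is achiral; the stereocentres of the cyclobutenone (C4) and of the chromane (C2) are formed racemic and are erased by ring opening and by silanol elimination.

Key step: step 3

Remark on the chemistry: the 4'-phenol is carried as its TBS ether, so that one silylation of acetosyringone gives the dienophile and the last step is a fluoride desilylation. Cyclobutenone 7 is assumed to be thermally labile and is kept cold and used at once.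

**Step 1**
Reactants: 1 acetosyringone
Product: 2 tert-butyl{[1-(4-{[tert-butyl(dimethyl)silyl]oxy}-3,5-dimethoxyphenyl)ethenyl]oxy}dimethylsilane
Conditions: TBSOTf (2.3 equiv), Et3N (3.5 equiv), CH2Cl2, 0 °C to rt; filtration through Et3N-deactivated silica
Reagents that add atoms: tert-butyldimethylsilyl trifluoromethanesulfonate (TBSOTf), CC(C)(C)[Si](C)(C)OS(=O)(=O)C(F)(F)F
Why: A silyl triflate with a tertiary amine silylates the phenol and converts the methyl ketone, which can enolise in one direction only, into its silyl enol ether in the same flask (soft enolisation with O-silylation); no stereocentre is formed.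

**Step 2**
Reactants: 3 methoxyallene; 4 dimethyl squarate
Product: 7 racemic 2,3,4-trimethoxy-4-(1-methoxypropa-1,2-dien-1-yl)cyclobut-2-en-1-one, via 1-lithio-1-methoxyallene 5 (not isolated), via lithium cyclobutenolate 6 (not isolated)
Conditions: n-BuLi (1.1 equiv), THF, −78 °C; then 4, THF, −78 °C; then MeOTf (1.5 equiv), −78 to −20 °C; cold aq. NaHCO3, rapid chromatography at 0 °C on Et3N-deactivated silica
Reagents that add atoms: methyl trifluoromethanesulfonate (MeOTf), COS(=O)(=O)C(F)(F)F
Why: Methoxyallene is lithiated at C1, the allenyllithium adds 1,2 to one of the two equivalent carbonyl groups of the squarate at low temperature, and the tertiary lithium alkoxide is O-methylated in situ before it can cyclise onto the allene or ring-open (organolithium carbonyl addition, then alkoxide alkylation); the quaternary stereocentre forms racemic and is erased in step 3.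

**Step 3**
Reactants: 7 racemic 2,3,4-trimethoxy-4-(1-methoxypropa-1,2-dien-1-yl)cyclobut-2-en-1-one; 2 tert-butyl{[1-(4-{[tert-butyl(dimethyl)silyl]oxy}-3,5-dimethoxyphenyl)ethenyl]oxy}dimethylsilane
Product: 10 racemic tert-butyl{[2-(4-{[tert-butyl(dimethyl)silyl]oxy}-3,5-dimethoxyphenyl)-5,6,7,8-tetramethoxy-3,4-dihydro-2H-chromen-2-yl]oxy}dimethylsilane, via allenylketene 8 (not isolated), via o-quinone methide 9 (not isolated)
Conditions: 2 (3 equiv), PhMe, 80 °C, 7 added over 4 h by syringe pump, Ar, base-washed glassware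
Reagents that add atoms: none
Why: Heating opens the cyclobutenone by conrotatory 4π electrocyclic ring opening with the C4 methoxy group turning outward, so that the allenyl group lies cis to the ketene in 8, and 6π electrocyclisation between the ketene carbon and the central allene carbon then forms the C4a–C8a bond and closes ring A as the tetramethoxy o-quinone methide 9. Its oxadiene O1=C8a–C4a=C4 is captured by the electron-rich silyl enol ether 2 in an inverse-electron-demand hetero-Diels–Alder reaction that forms C3–C4 and O1–C2, closes ring C and restores the aromaticity of ring A. The closest known reaction type is the thermal ring expansion of 4-allenylcyclobutenones to o-quinone methides with capture by electron-rich alkenes in the same flask. Ring A therefore closes by a 6π electrocyclisation and ring C by an intermolecular (4+2) cycloaddition. The only new stereocentre, the ketal carbon C2, forms without control as a racemate and is removed in step 4, while the stereocentre of 7 is lost on ring opening. The step needs the regiochemistry in which the CH2 terminus of 2 bonds to the exocyclic methylene of 9, which the matched polarity of the partners (largest LUMO coefficient at the exocyclic carbon, largest HOMO coefficient at the enol ether CH2) should secure, and slow release of 9 into an excess of 2 should hold back its dimerisation.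

**Step 4**
Reactants: 10 racemic tert-butyl{[2-(4-{[tert-butyl(dimethyl)silyl]oxy}-3,5-dimethoxyphenyl)-5,6,7,8-tetramethoxy-3,4-dihydro-2H-chromen-2-yl]oxy}dimethylsilane
Product: 11 tert-butyl[2,6-dimethoxy-4-(5,6,7,8-tetramethoxy-4H-chromen-2-yl)phenoxy]dimethylsilane
Conditions: PPTS (10 mol %), 4 Å MS, PhMe, 80 °C
Reagents that add atoms: none
Why: Protonation of the silyl ketal expels tert-butyldimethylsilanol to give an oxocarbenium ion stabilised by O1 and ring B, which loses a C3 proton to the conjugated 2-aryl-4H-chromene (acid-catalysed E1 elimination of a mixed ketal to an enol ether); the aryl silyl ether should tolerate the weak acid and the C2 stereocentre disappears.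

**Step 5**
Reactants: 11 tert-butyl[2,6-dimethoxy-4-(5,6,7,8-tetramethoxy-4H-chromen-2-yl)phenoxy]dimethylsilane
Product: 12 silyl-protected flavone 2-(4-{[tert-butyl(dimethyl)silyl]oxy}-3,5-dimethoxyphenyl)-5,6,7,8-tetramethoxy-4H-chromen-4-one
Conditions: t-BuOOH (5.5 M in decane, 4 equiv), Rh2(cap)4 (dirhodium tetracaprolactamate, 1 mol %), K2CO3 (0.5 equiv), CH2Cl2, rt
Reagents that add atoms: tert-butyl hydroperoxide (t-BuOOH), CC(C)(C)OO
Why: The C4 methylene is benzylic to ring A and allylic to the C2=C3 enol ether, so the tert-butylperoxyl radical should abstract hydrogen there and the resulting mixed peroxide should collapse to the conjugated pyranone carbonyl (Kornblum–DeLaMare-type fragmentation), an allylic-benzylic C–H oxidation of the kind that converts xanthenes and chromenes into xanthones and chromones.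

**Step 6**
Reactants: 12 silyl-protected flavone 2-(4-{[tert-butyl(dimethyl)silyl]oxy}-3,5-dimethoxyphenyl)-5,6,7,8-tetramethoxy-4H-chromen-4-one
Product: 13 the target 4'-hydroxy-3',5,5',6,7,8-hexamethoxyflavone
Conditions: TBAF (1.1 equiv), AcOH (1.1 equiv), THF, 0 °C
Reagents that add atoms: none
Why: Fluoride cleaves the aryl O–Si bond (fluoride-mediated desilylation) under buffered conditions that should leave the flavone and the six methyl ethers untouched.

**Compound list**

1 | acetosyringone, 1-(4-hydroxy-3,5-dimethoxyphenyl)ethan-1-one | CC(=O)c1cc(OC)c(O)c(OC)c1 | starting material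
2 | tert-butyl{[1-(4-{[tert-butyl(dimethyl)silyl]oxy}-3,5-dimethoxyphenyl)ethenyl]oxy}dimethylsilane | C=C(O[Si](C)(C)C(C)(C)C)c1cc(OC)c(O[Si](C)(C)C(C)(C)C)c(OC)c1 | intermediate
3 | methoxyallene, 1-methoxypropa-1,2-diene | C=C=COC | starting material
4 | dimethyl squarate, 3,4-dimethoxycyclobut-3-ene-1,2-dione | COC1=C(OC)C(=O)C1=O | starting material
5 | 1-lithio-1-methoxyallene, (1-methoxypropa-1,2-dien-1-yl)lithium | [Li]C(OC)=C=C | intermediate
6 | lithium 2,3-dimethoxy-1-(1-methoxypropa-1,2-dien-1-yl)-4-oxocyclobut-2-en-1-olate (racemic) | [Li]OC1(C(OC)=C=C)C(OC)=C(OC)C1=O | intermediate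
7 | 2,3,4-trimethoxy-4-(1-methoxypropa-1,2-dien-1-yl)cyclobut-2-en-1-one (racemic) | COC1=C(OC)C(OC)(C(OC)=C=C)C1=O | intermediate
8 | (3Z)-2,3,4,5-tetramethoxyhepta-1,3,5,6-tetraen-1-one (allenylketene) | O=C=C(OC)/C(OC)=C(\C(OC)=C=C)OC | intermediate
9 | 2,3,4,5-tetramethoxy-6-methylidenecyclohexa-2,4-dien-1-one (o-quinone methide) | C=C1C(=O)C(OC)=C(OC)C(OC)=C1OC | intermediate
10 | tert-butyl{[2-(4-{[tert-butyl(dimethyl)silyl]oxy}-3,5-dimethoxyphenyl)-5,6,7,8-tetramethoxy-3,4-dihydro-2H-chromen-2-yl]oxy}dimethylsilane (racemic) | COc1cc(C2(O[Si](C)(C)C(C)(C)C)CCc3c(OC)c(OC)c(OC)c(OC)c3O2)cc(OC)c1O[Si](C)(C)C(C)(C)C | intermediate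
11 | tert-butyl[2,6-dimethoxy-4-(5,6,7,8-tetramethoxy-4H-chromen-2-yl)phenoxy]dimethylsilane | COc1cc(C2=CCc3c(OC)c(OC)c(OC)c(OC)c3O2)cc(OC)c1O[Si](C)(C)C(C)(C)C | intermediate
12 | 2-(4-{[tert-butyl(dimethyl)silyl]oxy}-3,5-dimethoxyphenyl)-5,6,7,8-tetramethoxy-4H-chromen-4-one | COc1cc(-c2cc(=O)c3c(OC)c(OC)c(OC)c(OC)c3o2)cc(OC)c1O[Si](C)(C)C(C)(C)C | intermediate
13 | 4'-hydroxy-3',5,5',6,7,8-hexamethoxyflavone | COc1cc(-c2cc(=O)c3c(OC)c(OC)c(OC)c(OC)c3o2)cc(OC)c1O | target

**Step count**

Total steps: 6. Longest linear sequence: 5 steps (1 to 2, then steps 3 to 6; the branch from 3 and 4 through 7 has the same length).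

**Steps most likely to fail**

Step 3. Dimerisation of the transient o-quinone methide, or protodesilylation of the enol ether by adventitious acid at 80 °C, may outrun the bimolecular cycloaddition. The fallback replaces the silyl enol ether by a far more nucleophilic enamine, a classical partner of o-quinone methides. It sets out from 1: silylation of the phenol alone (TBSCl, imidazole, DMF) should give 1-(4-{[tert-butyl(dimethyl)silyl]oxy}-3,5-dimethoxyphenyl)ethan-1-one F1, and condensation with morpholine (TiCl4, PhMe, 0 °C to rt) the enamine 4-[1-(4-{[tert-butyl(dimethyl)silyl]oxy}-3,5-dimethoxyphenyl)ethenyl]morpholine F2. Thermolysis of 7 in its presence should give, by the same cascade, the aminal 4-[2-(4-{[tert-butyl(dimethyl)silyl]oxy}-3,5-dimethoxyphenyl)-5,6,7,8-tetramethoxy-3,4-dihydro-2H-chromen-2-yl]morpholine F3. Brief warming with AcOH in PhMe expels morpholine and the route is rejoined at 11.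

Step 5. The delocalised C4/C2 radical may be captured at C2, or the peroxide may attack the electron-rich enol ether double bond, so that ring cleavage competes with ketone formation. The fallback sets out from 10 and installs the C4 oxygen by hydride abstraction before the C2=C3 double bond exists; it also bypasses step 4. DDQ in wet, buffered CH2Cl2 at 0 °C should oxidise the C4–H bond of the chromane, which O1 and the C5 and C7 methoxy groups activate as in 5,7-dioxygenated flavans, to 2-{[tert-butyl(dimethyl)silyl]oxy}-2-(4-{[tert-butyl(dimethyl)silyl]oxy}-3,5-dimethoxyphenyl)-5,6,7,8-tetramethoxy-3,4-dihydro-2H-chromen-4-ol F4. Dess–Martin periodinane should give the ketone 2-{[tert-butyl(dimethyl)silyl]oxy}-2-(4-{[tert-butyl(dimethyl)silyl]oxy}-3,5-dimethoxyphenyl)-5,6,7,8-tetramethoxy-2,3-dihydro-4H-chromen-4-one F5. Catalytic p-TsOH in PhMe then eliminates silanol from the position β to the carbonyl, as in the dehydration of 2-hydroxyflavanones, and the route is rejoined at 12.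

Step 2. O-Methylation of the congested tertiary lithium alkoxide may be slow, so that on warming it cyclises onto the allene or ring-opens, and the labile methyl ether may be lost during work-up. The fallback carries this oxygen as a silyl ether and methylates it late. It sets out from 6: trapping at −78 °C with Me3SiCl should give 2,3-dimethoxy-4-(1-methoxypropa-1,2-dien-1-yl)-4-[(trimethylsilyl)oxy]cyclobut-2-en-1-one F6. The cascade of step 3 with 2 should then give tert-butyl{[2-(4-{[tert-butyl(dimethyl)silyl]oxy}-3,5-dimethoxyphenyl)-5,7,8-trimethoxy-6-[(trimethylsilyl)oxy]-3,4-dihydro-2H-chromen-2-yl]oxy}dimethylsilane F7. Selective methanolysis of the aryl trimethylsilyl ether (K2CO3, MeOH, 0 °C) should give 2-{[tert-butyl(dimethyl)silyl]oxy}-2-(4-{[tert-butyl(dimethyl)silyl]oxy}-3,5-dimethoxyphenyl)-5,7,8-trimethoxy-3,4-dihydro-2H-chromen-6-ol F8. Methylation of this phenol (MeI, K2CO3, acetone) rejoins the route at 10.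

**Further compounds**

F1 | step 3 | 1-(4-{[tert-butyl(dimethyl)silyl]oxy}-3,5-dimethoxyphenyl)ethan-1-one | CC(=O)c1cc(OC)c(O[Si](C)(C)C(C)(C)C)c(OC)c1
F2 | step 3 | 4-[1-(4-{[tert-butyl(dimethyl)silyl]oxy}-3,5-dimethoxyphenyl)ethenyl]morpholine | C=C(N1CCOCC1)c1cc(OC)c(O[Si](C)(C)C(C)(C)C)c(OC)c1
F3 | step 3 | 4-[2-(4-{[tert-butyl(dimethyl)silyl]oxy}-3,5-dimethoxyphenyl)-5,6,7,8-tetramethoxy-3,4-dihydro-2H-chromen-2-yl]morpholine (racemic) | COc1cc(C2(N3CCOCC3)CCc3c(OC)c(OC)c(OC)c(OC)c3O2)cc(OC)c1O[Si](C)(C)C(C)(C)C
F4 | step 5 | 2-{[tert-butyl(dimethyl)silyl]oxy}-2-(4-{[tert-butyl(dimethyl)silyl]oxy}-3,5-dimethoxyphenyl)-5,6,7,8-tetramethoxy-3,4-dihydro-2H-chromen-4-ol (racemic, mixture of diastereomers) | COc1cc(C2(O[Si](C)(C)C(C)(C)C)CC(O)c3c(OC)c(OC)c(OC)c(OC)c3O2)cc(OC)c1O[Si](C)(C)C(C)(C)C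
F5 | step 5 | 2-{[tert-butyl(dimethyl)silyl]oxy}-2-(4-{[tert-butyl(dimethyl)silyl]oxy}-3,5-dimethoxyphenyl)-5,6,7,8-tetramethoxy-2,3-dihydro-4H-chromen-4-one (racemic) | COc1cc(C2(O[Si](C)(C)C(C)(C)C)CC(=O)c3c(OC)c(OC)c(OC)c(OC)c3O2)cc(OC)c1O[Si](C)(C)C(C)(C)C
F6 | step 2 | 2,3-dimethoxy-4-(1-methoxypropa-1,2-dien-1-yl)-4-[(trimethylsilyl)oxy]cyclobut-2-en-1-one (racemic) | COC1=C(OC)C(O[Si](C)(C)C)(C(OC)=C=C)C1=O
F7 | step 2 | tert-butyl{[2-(4-{[tert-butyl(dimethyl)silyl]oxy}-3,5-dimethoxyphenyl)-5,7,8-trimethoxy-6-[(trimethylsilyl)oxy]-3,4-dihydro-2H-chromen-2-yl]oxy}dimethylsilane (racemic) | COc1cc(C2(O[Si](C)(C)C(C)(C)C)CCc3c(OC)c(O[Si](C)(C)C)c(OC)c(OC)c3O2)cc(OC)c1O[Si](C)(C)C(C)(C)C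
F8 | step 2 | 2-{[tert-butyl(dimethyl)silyl]oxy}-2-(4-{[tert-butyl(dimethyl)silyl]oxy}-3,5-dimethoxyphenyl)-5,7,8-trimethoxy-3,4-dihydro-2H-chromen-6-ol (racemic) | COc1cc(C2(O[Si](C)(C)C(C)(C)C)CCc3c(OC)c(O)c(OC)c(OC)c3O2)cc(OC)c1O[Si](C)(C)C(C)(C)C
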